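This closed, stirred vessel holds a charge of solid substrate at 40 °C. I have followed it as cedar up to 30.0 h, and oak is the same charge run cooler.

| flask | solid substrate | temperature | remark | time |
|---|---|---|---|---|
| cedar | 0.50 M | 40 °C | the very flask that is asked about, followed so far |  |
| oak | 0.50 M | 35 °C | run made earlier |  |
| flask | 0.50 M | 40 °C |  | 40 h |

| run | time / h | ring / % |
|---|---|---|
| cedar | 1.50 | 2.7 |
| cedar | 5.00 | 15.7 |
| cedar | 10.0 | 20.5 |
| cedar | 15.0 | 19.6 |
| cedar | 20.0 | 18.6 |
| cedar | 25.0 | 18.9 |
| cedar | 30.0 | 19.0 |
| oak | 1.50 | 1.7 |
| oak | 5.00 | 10.4 |
| oak | 10.0 | 16.9 |
| oak | 15.0 | 17.4 |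
| oak | 20.0 | 17.2 |
| oak | 25.0 | 16.2 |
| oak | 30.0 | 15.9 |

(each reading ± 0.5 percentage points)

- ring, in percent of the solid substrate first charged, at 40 h
- the remedy with the largest gain of ring, or "none" below 2 percentage points (dusk / dawn / summer / none)
- ring present, with what was taken out counted in, in percent of the solid substrate first charged, after dusk
- ring present, with what was taken out counted in, in percent of the solid substrate first charged, after summer

- dusk: at 40 h take out 90 % of the ring then present, then wait 20 h
- dawn: at 40 h raise the temperature by 15 K, then wait 20 h
- summer: change nothing and wait 20 h more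

- given per volume of solution although it is solid: solid substrate
- ring that was removed still counts
- at the start none of the solid substrate is in solution

I look at the rate of ring, not at its amount. In cedar ring climbs by 0.0371 /h of the charge between 1.50 h and 5.00 h, but by 0.00960 /h up to 10.0 h, so the net rate has shrunk by a factor of 3.86. From 15.0 h on it is lost in a scatter of 0.5 percentage points. I take the ring already present as the brake, so dividing that fall in rate by the ring gained between the two windows gives 0.309 /h. The natural logarithm of two divided by this is the refill half-time, a relaxation half-life read from the readings, the time in which the gap between ring and its flat level halves: 2.24 h.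

The 20 h of waiting is 8.93 half-times, longer than one, so I expect each remedy to reach its new flat level and I compare end levels. Taking out 90 % and refilling gains me 17 points. From oak to cedar the last reading rises by a factor of 1.19, and 3 such steps make up the rise of 15 K, so heating gains me 13 points. I therefore choose dusk, since its gain is larger.

The forecast also names dusk, with 18.9 % now, 18.8 % after summer and 34 % after dusk, a dusk gain of 15 points that is smaller than mine, on the ground that “20 h is several relaxation times”.

The flask gives 19.5 % at 40 h, 21.4 % after summer and 33.7 % after dusk, but the best remedy is dawn, gaining 20 points against 14 points for dusk and 1.9 points for summer.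

    starting material → ring (k = 0.00168 /min, Ea = 106 kJ/mol)
    2 starting material ⇌ open dimer (K = 21.4 /M, k = 0.00532 /M/min, Ea = 75.0 kJ/mol, ΔH = −13.0 kJ/mol)
    solid substrate ⇌ starting material, rate k3*(cs3 - [starting material]) while solid is left; crystals form when [starting material] > cs3 (solubility = 0.460 M, k = 0.00641 /min)
    ring ⇌ isomer of the product (K = 2.53, k = 0.00243 /min, Ea = 95.0 kJ/mol, ΔH = −39.0 kJ/mol)
    (constants at 40 °C)

Dusk's flask holds 16.1 % of ring again after 8.93 of my half-times. The neighbour flask, the same charge held at 55 °C from the start, has had 17.9 of these half-times, as read at 40 °C, and it stands at 42.9 % at 40 h, 23 points above the asked flask, while the gain of dawn is 20 points.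

The readings were computed with made-up constants; noise was put on by code.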